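## Analysis of the target

Compound 13 is made of two identical 2,2-dimethylchroman units whose C6 atoms are bonded to one methine carbon that also carries a 5-methylhexyl chain (a 6-methylheptane-1,1-diyl bridge). In each unit the benzene ring (ring A) is hexasubstituted: C4a and C8a belong to the dihydropyran ring (ring B, O1 on C8a), C5 and C7 carry free hydroxyls, C6 carries the bridge and C8 a 2-methylbutanoyl group. The only stereocentres are the two α-carbons of the acyl groups, both (R). They sit in separate halves, too far apart to influence each other, and because the two aryl groups are identical the bridging methine is not stereogenic. These centres are α to aryl ketones and can epimerise by enolisation; the phloroglucinol-type rings oxidise easily, and the doubly ortho-oxygenated diarylmethane can be cleaved by strong acid. The synthesis is hard for two reasons: the three oxygens of each ring must be told apart around a crowded bridge, and two remote, labile stereocentres must be set with absolute control and no neighbouring centre to relay it. The strategy rests on the position of each C8 carbonyl ortho to the free C7 hydroxyl. A formyl group on C8 is therefore a salicylaldehyde unit, whose C–H bond can be added across a diene under phenoxide direction, making the carbonyl–C(α) bond and the methyl-bearing centre in one event, with a vinyl group as the latent ethyl group.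

## Retrosynthetic reasoning

**13 back to 11.** The two ethyl groups are traced to vinyl groups and the two C5 hydroxyls to benzyl ethers, so one catalytic hydrogenation finishes the synthesis. Vinyl ranks at C(α) exactly as ethyl does (below the carbonyl carbon, above methyl), so the (R) centres of 11 map directly onto those of 13. The forward step must saturate the terminal alkenes before they can move into conjugation with the ketone.

**11 back to 8 and two molecules of 9.** The two C(=O)–C(α) bonds are cut. This is the bond that carries the stereocentre, and it lies next to a carbonyl that is ortho to the C7 phenol, so both the bond and the centre can come from a formyl C–H bond of bis-aldehyde 8 and one molecule of butadiene 9 per site under a chiral rhodium catalyst. The gain is two skeletal bonds and both stereocentres in one operation from a C4 feedstock, with no chiral acyl donor and no Friedel–Crafts acylation of a ring that already holds an epimerisable centre. The forward reaction has to be branched-selective and enantioselective at each site. It is placed after the dimerisation so that the β,γ-unsaturated ketones never meet the acid used to build the bridge.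

**8 back to two molecules of 5 and aldehyde 6.** The two aryl–CH bonds at C6 are cut. The cut uses the symmetry of the target, and C6 of chroman 5 is the only unsubstituted ring carbon, ortho to two oxygens, para to O1 and meta to the formyl group. The forward reaction is a twofold electrophilic substitution by one aliphatic aldehyde, which must be favoured over reaction at the much less electrophilic ring formyl groups.

**5 back to 2 and prenol 3.** The O1–C2 and C4–C4a bonds of ring B are cut. In phenol 2 the two free ring carbons are equivalent, and the benzyl ether on the para oxygen leaves only an ortho hydroxyl next to the new prenyl group. Ring closure can therefore only place the pyran oxygen on C8a, next to the formyl group, and the benzyl ether on C5. The same benzyl group later keeps the C5 oxygen out of the rhodium chemistry and leaves in the final hydrogenation.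

**2 back to 1.** The benzyl ether is cut from the para oxygen of the commercial trihydroxybenzaldehyde 1. The formyl carbon is carried from the start on purpose. If C8 carried an ester instead, the dimer would need hydride reduction and reoxidation, passing through 2-hydroxybenzyl alcohols on a phloroglucinol ring. Such alcohols ionise to ortho-quinone methides and are prone to over-reduction to the methyl arene. Starting at the aldehyde oxidation level saves two steps on the most valuable intermediate.

## Alternatives that were turned down

Alternative 1: Both benzene rings assembled by a double Danheiser annulation.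
- Disconnection: each benzene ring is split into a two-carbon alkyne unit (C5, C6) and a four-carbon cyclobutenone unit (C7, C8, C8a, C4a).
- Forward key step: the skipped bis(siloxyalkyne) A2, whose central carbon already bears the 5-methylhexyl chain, is heated with two equivalents of the pyran-fused 3-alkoxycyclobutenone A3. Electrocyclic opening to a vinylketene, [2+2] addition to the ynol ether, a second 4π opening and 6π closure would form C6–C7, C4a–C5 and C7–C8 in each half. The product is bis-phenol A1, with the C5 oxygen silylated and C7–OH free.
- For: every ring substituent is placed by the pericyclic cascade, so the ring oxygens are differentiated and the crowded diarylmethine exists before the arenes do. On these two points it is stronger than the chosen route, which depends on a para-selective benzylation and a Friedel–Crafts dimerisation.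
- Against: A2 is a 1,4-diyne with a doubly propargylic hydrogen that isomerises easily to allenes, and its two ynol silyl ethers require a twofold ester homologation. A3 needs its own multistep synthesis. A1 still lacks both acyl groups, so acylation at C8 between two oxygens and both stereocentres remain unsolved, most likely by a chiral acid chloride under Lewis acid, which endangers the α-centre.
- Comparison: the route would be well over twice as long and postpones the stereochemical problem. The chosen plan reaches its key precursor 8 in three steps and makes both acyl groups with their stereocentres in one step.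

Alternative 2: Both pyran rings closed by gold-mediated hydroarylation of aryl propargyl ethers.
- Disconnection: the C4–C4a bonds of both pyran rings, leaving aryl 1,1-dimethylpropargyl ethers.
- Forward key step: bis(propargyl ether) A5 already carries both (R)-2-methylbutanoyl groups, the C5 benzyl ethers and the free C7 hydroxyls. With Ph3PAuNTf2 as π-acid, each terminal alkyne would be attacked in 6-endo fashion by C4a, the only free ring carbon, giving bis(2H-chromene) A4. One hydrogenation would then saturate C3=C4 and remove the benzyl groups.
- For: cyclisation of aryl propargyl ethers to 2,2-dimethylchromenes is well established, the regiochemistry is fixed, and the endgame is a single hydrogenation as in the chosen route. Because the acyl groups are present before the key step, their stereocentres would come from a conventional (R)-2-methylbutanoyl donor. That rests on firmer precedent than an asymmetric hydroacylation, and on this point the alternative is stronger.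
- Against: the acylation must be done on a phloroglucinol under Friedel–Crafts or Fries conditions, where α-branched acyl groups are prone to partial racemisation. The centres must then survive base-mediated O-alkylation with a tertiary propargyl electrophile and gold catalysis next to a chelated phenol and an enolisable ketone. Etherifying the C8a oxygen rather than the C7 oxygen, both ortho to the ketone, is a further unsolved selectivity.
- Comparison: several more steps, all carried out after the stereocentres exist. The chosen route creates the centres in the penultimate step, exposes them to one further operation, and builds ring B in one early step from prenol 3.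

Alternative 3: The aryl ether bonds of both pyran rings made at the end by palladium catalysis.
- Disconnection: the O1–C8a bonds of both pyran rings.
- Forward key step: bis(aryl bromide) A7 has a 3-hydroxy-3-methylbutyl chain on C4a and bromine on C8a of each ring. A zerovalent palladium catalyst formed from Pd(OAc)2 and 2-(di-tert-butylphosphino)-1,1'-binaphthyl, with Cs2CO3 as base, would take it through oxidative addition, alkoxide binding and C–O reductive elimination, closing both six-membered rings to give tetra-benzyl ether A6.
- For: intramolecular palladium-catalysed etherification with tertiary alcohols is an established chroman synthesis, a tertiary alkoxide has no β-hydrogen to lose, and the position of the pyran oxygen is fixed by the bromine. On regiochemical certainty for ring B it is stronger than an acid-mediated annulation.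
- Against: oxidative addition into so electron-rich an aryl bromide is slow, and protodebromination competes. A7 requires a long sequence to differentiate, brominate and dimerise pentasubstituted arenes. A6 lacks the acyl groups and has all phenols benzylated, so C8 acylation, selective unmasking and both stereocentres are still open.
- Comparison: it spends its key step on a ring that the chosen route closes in one operation at the outset, and leaves the real problem, the two stereocentres, unanswered.

Key step: step 4

Assumption 1: the sense of induction of the bisphosphine cannot be predicted for this new reaction. The DTBM-SEGPHOS antipode that gives (2R,2'R)-11 is meant; a trial with aldehyde 5 shows which one this is.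
Assumption 2: 6-methylheptanal (6) is treated as a purchasable aldehyde.

## Route

Step 1
Reactants: 1 2,4,6-trihydroxybenzaldehyde
Product: 2 4-(benzyloxy)-2,6-dihydroxybenzaldehyde
Conditions: BnBr (1.0 equiv), NaHCO3 (1.2 equiv), DMF, 40 °C
Reagents that add atoms: benzyl bromide, BrCc1ccccc1
Why: Williamson etherification of the monophenoxide; the C4 hydroxyl, para to the formyl group, is the most acidic and least hindered, while the ortho hydroxyls are flanked by the formyl group and share a hydrogen bond to its oxygen, so a weak base and one equivalent of halide should favour the 4-O-benzyl ether. Any ortho or dibenzyl ether would be removed by chromatography.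

Step 2
Reactants: 2 4-(benzyloxy)-2,6-dihydroxybenzaldehyde; 3 prenol (3-methylbut-2-en-1-ol)
Product: 5 5-(benzyloxy)-7-hydroxy-2,2-dimethylchromane-8-carbaldehyde, via prenylphenol 4 (not isolated)
Conditions: 3 (1.0 equiv), BF3·OEt2 (30 mol%), 1,4-dioxane, 25 to 50 °C
Reagents that add atoms: none
Why: Lewis-acid Friedel–Crafts prenylation at one of the two equivalent free ring carbons gives 4; protonation of its trisubstituted alkene gives a tertiary cation that is captured by the only adjacent free hydroxyl, so the pyran oxygen ends up ortho to the formyl group and the benzyl ether at C5. One equivalent of 3 limits a second annulation at the remaining ring carbon.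

Step 3
Reactants: 5 5-(benzyloxy)-7-hydroxy-2,2-dimethylchromane-8-carbaldehyde (two molecules); 6 6-methylheptanal
Product: 8 6,6'-(6-methylheptane-1,1-diyl)bis[5-(benzyloxy)-7-hydroxy-2,2-dimethylchromane-8-carbaldehyde], via carbinol 7 (not isolated)
Conditions: 5 (2.2 equiv), 6 (1.0 equiv, slow addition), pTsOH·H2O (10 mol%), toluene, 60 °C
Reagents that add atoms: none
Why: Acid-catalysed phenol–aldehyde condensation (hydroxyalkylation, then Friedel–Crafts alkylation): C6 of 5 attacks the protonated aliphatic aldehyde, and carbinol 7 ionises to a benzylic cation (a protonated ortho-quinone methide) that a second molecule of 5 captures at C6. The ring formyl groups are hydrogen-bonded vinylogous esters and far less electrophilic than 6, and slow addition of 6 to excess 5 suppresses its self-aldol reaction.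

Step 4
Reactants: 8 6,6'-(6-methylheptane-1,1-diyl)bis[5-(benzyloxy)-7-hydroxy-2,2-dimethylchromane-8-carbaldehyde]; 9 buta-1,3-diene (two molecules)
Product: 11 (2R,2'R)-1,1'-[(6-methylheptane-1,1-diyl)bis(5-(benzyloxy)-7-hydroxy-2,2-dimethylchromane-6,8-diyl)]bis(2-methylbut-3-en-1-one), via mono-adduct 10 (not isolated)
Conditions: [Rh(cod)Cl]2 (5 mol%), DTBM-SEGPHOS (11 mol%, antipode chosen for the (2R,2'R) diketone), K3PO4 (20 mol%), 9 (10 equiv, as a THF solution), THF, 40 °C, sealed tube
Reagents that add atoms: none
Why: Proposed new method: K3PO4 generates the C7 phenoxide, which binds monovalent rhodium bearing the bisphosphine and directs oxidative addition of the adjacent formyl C–H bond to give a five-membered acyl–aryloxide chelate of trivalent rhodium hydride, in which the chelate holds back decarbonylation. Migratory insertion of one molecule of 9 into the Rh–H bond then produces an η3-1-methylallyl ligand, and C–C reductive elimination between the acyl carbon and the methyl-bearing allyl terminus releases the branched 2-methylbut-3-enoyl ketone and regenerates monovalent rhodium; the second formyl group of mono-adduct 10 takes up the second molecule of 9 in the same way. The closest known reactions are rhodium- and cobalt-catalysed hydroacylations of 1,3-dienes with salicylaldehydes, which give α-methyl β,γ-unsaturated ketones, and enantioselective rhodium–bisphosphine hydroacylations of other alkenes with salicylaldehydes; an enantioselective addition to butadiene itself, run twice on one substrate, has not been shown. No ring is closed. Each new stereocentre (the α-carbon of each acyl group) is set under catalyst control: the bisphosphine on the chelated rhodium decides which face of the 1-methylallyl ligand meets the acyl carbon. The two sites are remote and react independently, so minor-sense events should end up mainly in (R,S) diastereomers, which are in principle separable from 11 and leave it enriched beyond the single-site selectivity. The step needs branched rather than linear (1,4) coupling, for which the tendency of rhodium allyls to form bonds at the more substituted terminus and the crowded chelate are relied on, and it needs the product to survive, so low base loading, 40 °C and prompt work-up are used to prevent enolisation of the new centre and migration of the alkene into conjugation. The C5 hydroxyls are kept as benzyl ethers so that only the chelating C7 phenoxide is present.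

Step 5
Reactants: 11 (2R,2'R)-1,1'-[(6-methylheptane-1,1-diyl)bis(5-(benzyloxy)-7-hydroxy-2,2-dimethylchromane-6,8-diyl)]bis(2-methylbut-3-en-1-one)
Product: 13 (2R,2'R)-1,1'-[(6-methylheptane-1,1-diyl)bis(5,7-dihydroxy-2,2-dimethylchromane-6,8-diyl)]bis(2-methylbutan-1-one), via saturated dibenzyl ether 12 (not isolated)
Conditions: H2 (1 atm), Pd/C (10%), EtOAc, 20 °C, stopped as soon as 12 is consumed
Reagents that add atoms: none
Why: Heterogeneous hydrogenation: the monosubstituted vinyl groups should be saturated first (to 12) and the two aryl benzyl ethers then hydrogenolysed, while the chelated, electron-rich aryl ketones are not reduced at 1 atm. The α-centres are not touched, and since vinyl and ethyl have the same rank at C(α) the (R) descriptor is unchanged, provided the alkene is saturated before it can migrate.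

## Compound list

1 | 2,4,6-trihydroxybenzaldehyde | O=Cc1c(O)cc(O)cc1O | starting material
2 | 4-(benzyloxy)-2,6-dihydroxybenzaldehyde | O=Cc1c(O)cc(OCc2ccccc2)cc1O | intermediate
3 | prenol (3-methylbut-2-en-1-ol) | CC(C)=CCO | starting material
4 | 4-(benzyloxy)-2,6-dihydroxy-3-(3-methylbut-2-en-1-yl)benzaldehyde | O=Cc1c(O)cc(OCc2ccccc2)c(CC=C(C)C)c1O | intermediate (not isolated)
5 | 5-(benzyloxy)-7-hydroxy-2,2-dimethylchromane-8-carbaldehyde | O=Cc1c(O)cc(OCc2ccccc2)c2CCC(C)(C)Oc12 | intermediate
6 | 6-methylheptanal | CC(C)CCCCC=O | starting material
7 | 5-(benzyloxy)-7-hydroxy-6-(1-hydroxy-6-methylheptyl)-2,2-dimethylchromane-8-carbaldehyde (racemic) | CC(C)CCCCC(O)c1c(OCc3ccccc3)c2CCC(C)(C)Oc2c(C=O)c1O | intermediate (not isolated)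
8 | 6,6'-(6-methylheptane-1,1-diyl)bis[5-(benzyloxy)-7-hydroxy-2,2-dimethylchromane-8-carbaldehyde] | CC(C)CCCCC(c1c(OCc3ccccc3)c2CCC(C)(C)Oc2c(C=O)c1O)c1c(OCc3ccccc3)c2CCC(C)(C)Oc2c(C=O)c1O | intermediate
9 | buta-1,3-diene | C=CC=C | starting material
10 | 5-(benzyloxy)-6-{1-[5-(benzyloxy)-7-hydroxy-2,2-dimethyl-8-((2R)-2-methylbut-3-enoyl)chroman-6-yl]-6-methylheptyl}-7-hydroxy-2,2-dimethylchromane-8-carbaldehyde (both epimers at the bridging carbon) | CC(C)CCCCC(c1c(OCc3ccccc3)c2CCC(C)(C)Oc2c(C(=O)[C@H](C)C=C)c1O)c1c(OCc3ccccc3)c2CCC(C)(C)Oc2c(C=O)c1O | intermediate (not isolated)
11 | (2R,2'R)-1,1'-[(6-methylheptane-1,1-diyl)bis(5-(benzyloxy)-7-hydroxy-2,2-dimethylchromane-6,8-diyl)]bis(2-methylbut-3-en-1-one) | CC(C)CCCCC(c1c(OCc3ccccc3)c2CCC(C)(C)Oc2c(C(=O)[C@H](C)C=C)c1O)c1c(OCc3ccccc3)c2CCC(C)(C)Oc2c(C(=O)[C@H](C)C=C)c1O | intermediate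
12 | (2R,2'R)-1,1'-[(6-methylheptane-1,1-diyl)bis(5-(benzyloxy)-7-hydroxy-2,2-dimethylchromane-6,8-diyl)]bis(2-methylbutan-1-one) | CC(C)CCCCC(c1c(OCc3ccccc3)c2CCC(C)(C)Oc2c(C(=O)[C@H](C)CC)c1O)c1c(OCc3ccccc3)c2CCC(C)(C)Oc2c(C(=O)[C@H](C)CC)c1O | intermediate (not isolated)
13 | (2R,2'R)-1,1'-[(6-methylheptane-1,1-diyl)bis(5,7-dihydroxy-2,2-dimethylchromane-6,8-diyl)]bis(2-methylbutan-1-one) | CC[C@@H](C)C(=O)c1c(O)c(C(CCCCC(C)C)c2c(O)c3c(c(C(=O)[C@H](C)CC)c2O)OC(C)(C)CC3)c(O)c2c1OC(C)(C)CC2 | target

## Step count and risk

Total step count: 5. Longest linear sequence: 5 steps (1 to 13).

**Step 4 (key step).**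
- What may go wrong: reductive elimination at the unsubstituted allyl terminus (linear 1,4-coupling); poor enantioface selection; base-mediated enolisation that erodes the new centres or moves the alkene into conjugation, followed by oxa-Michael closure onto the C7 phenol; slow phenoxide binding because the C7 oxygen is flanked by the bulky C6 substituent; stalling after the first addition; decarbonylation.
- Why: the reaction type is untested on butadiene in enantioselective form, and the substrate is a hindered, electron-rich dimer.
- Fallback, known chemistry, from 8 and rejoining at 13: the two C7 hydroxyls of 8 are benzylated (BnBr, Cs2CO3, DMF, 60 °C) to the tetra-O-benzyl bis-aldehyde F1. Brown crotylboration of both formyl groups, with the (E)-crotyldiisopinocampheylborane antipode that makes the methyl-bearing carbon (R) (THF, −78 °C, then NaOH/H2O2), gives the bis(anti-homoallylic alcohol) F2. Buffered Dess–Martin oxidation (NaHCO3, CH2Cl2, 0 °C) removes the carbinol centres and gives the tetra-O-benzyl bis[(R)-2-methylbut-3-enoyl] ketone F3 without moving the double bond. Hydrogenation over Pd/C then saturates both vinyl groups and cleaves all four benzyl ethers to give 13.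

**Step 3.**
- What may go wrong: self-aldol condensation of the enolisable aldehyde; tautomerisation of the quinone methide stage to an alkenylphenol; a stalled second arylation because the new bond forms between two ortho,ortho'-dioxygenated rings.
- Fallback, from 5 and rejoining at 8: a three-component Betti condensation of 5, 6 and morpholine (EtOH, 60 °C) gives the Mannich base F4. On heating with a second equivalent of 5 in toluene at 110 °C it loses morpholine to the ortho-quinone methide under neutral conditions, and this is captured at C6 of 5 to give 8.

**Step 5.**
- What may go wrong: migration of the terminal double bond into conjugation by palladium hydride before saturation, which would scramble the α-centres; slow hydrogenolysis of the hindered C5 benzyl ethers.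
- Fallback, from 11 and rejoining at 13: the vinyl groups are reduced without metal by diimide (KO2CN=NCO2K, AcOH, MeOH/CH2Cl2, 0 °C) to give 12, which is isolated. The benzyl ethers are then hydrogenolysed over Pd(OH)2/C, when no allylic centre remains. No compound outside the numbered list arises (F0).

**Step 2.**
- What may go wrong: over-prenylation at the second ring carbon, O-prenylation, or stalling at the open prenylphenol, all typical of direct acid-mediated chroman annulation of a deactivated phloroglucinol.
- Fallback, from 2 and rejoining at 5: condensation of 2 with 3-methylbut-2-enal under ethylenediammonium diacetate (toluene, 110 °C; Knoevenagel-type addition, then oxa-6π electrocyclisation onto the only adjacent free hydroxyl) gives 5-(benzyloxy)-7-hydroxy-2,2-dimethyl-2H-chromene-8-carbaldehyde F5. Its C3=C4 bond is hydrogenated chemoselectively (H2, Pd/C poisoned with Ph2S, EtOAc), keeping the benzyl ether and the aldehyde, to give 5.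

## Further compounds

F1 | step 4 | 6,6'-(6-methylheptane-1,1-diyl)bis[5,7-bis(benzyloxy)-2,2-dimethylchromane-8-carbaldehyde] | CC(C)CCCCC(c1c(OCc3ccccc3)c2CCC(C)(C)Oc2c(C=O)c1OCc4ccccc4)c1c(OCc3ccccc3)c2CCC(C)(C)Oc2c(C=O)c1OCc4ccccc4
F2 | step 4 | (1R,1'R,2R,2'R)-1,1'-[(6-methylheptane-1,1-diyl)bis(5,7-bis(benzyloxy)-2,2-dimethylchromane-6,8-diyl)]bis(2-methylbut-3-en-1-ol) | CC(C)CCCCC(c1c(OCc3ccccc3)c2CCC(C)(C)Oc2c([C@H](O)[C@H](C)C=C)c1OCc4ccccc4)c1c(OCc3ccccc3)c2CCC(C)(C)Oc2c([C@H](O)[C@H](C)C=C)c1OCc4ccccc4
F3 | step 4 | (2R,2'R)-1,1'-[(6-methylheptane-1,1-diyl)bis(5,7-bis(benzyloxy)-2,2-dimethylchromane-6,8-diyl)]bis(2-methylbut-3-en-1-one) | CC(C)CCCCC(c1c(OCc3ccccc3)c2CCC(C)(C)Oc2c(C(=O)[C@H](C)C=C)c1OCc4ccccc4)c1c(OCc3ccccc3)c2CCC(C)(C)Oc2c(C(=O)[C@H](C)C=C)c1OCc4ccccc4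
F4 | step 3 | 5-(benzyloxy)-7-hydroxy-2,2-dimethyl-6-[6-methyl-1-(morpholin-4-yl)heptyl]chromane-8-carbaldehyde (racemic) | CC(C)CCCCC(N4CCOCC4)c1c(OCc3ccccc3)c2CCC(C)(C)Oc2c(C=O)c1O
F0 | step 5 | none | none
F5 | step 2 | 5-(benzyloxy)-7-hydroxy-2,2-dimethyl-2H-chromene-8-carbaldehyde | O=Cc1c(O)cc(OCc2ccccc2)c2C=CC(C)(C)Oc12
A1 | alternative 1 | 6,6'-(6-methylheptane-1,1-diyl)bis[2,2-dimethyl-5-(triisopropylsilyloxy)chroman-7-ol] | CC(C)CCCCC(c1c(O[Si](C(C)C)(C(C)C)C(C)C)c2CCC(C)(C)Oc2cc1O)c1c(O[Si](C(C)C)(C(C)C)C(C)C)c2CCC(C)(C)Oc2cc1O
A2 | alternative 1 | 3-(5-methylhexyl)-1,5-bis(triisopropylsilyloxy)penta-1,4-diyne | CC(C)CCCCC(C#CO[Si](C(C)C)(C(C)C)C(C)C)C#CO[Si](C(C)C)(C(C)C)C(C)C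
A3 | alternative 1 | 3,3-dimethyl-2-oxabicyclo[4.2.0]oct-1(6)-en-7-one | O=C1CC2=C1CCC(C)(C)O2
A4 | alternative 2 | (2R,2'R)-1,1'-[(6-methylheptane-1,1-diyl)bis(5-(benzyloxy)-7-hydroxy-2,2-dimethyl-2H-chromene-6,8-diyl)]bis(2-methylbutan-1-one) | CC(C)CCCCC(c1c(OCc3ccccc3)c2C=CC(C)(C)Oc2c(C(=O)[C@H](C)CC)c1O)c1c(OCc3ccccc3)c2C=CC(C)(C)Oc2c(C(=O)[C@H](C)CC)c1O
A5 | alternative 2 | (2R,2'R)-1,1'-{(6-methylheptane-1,1-diyl)bis[4-(benzyloxy)-2-hydroxy-6-((2-methylbut-3-yn-2-yl)oxy)-3,1-phenylene]}bis(2-methylbutan-1-one) | CC(C)CCCCC(c1c(OCc3ccccc3)cc(OC(C)(C)C#C)c(C(=O)[C@H](C)CC)c1O)c1c(OCc3ccccc3)cc(OC(C)(C)C#C)c(C(=O)[C@H](C)CC)c1O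
A6 | alternative 3 | 6,6'-(6-methylheptane-1,1-diyl)bis[5,7-bis(benzyloxy)-2,2-dimethylchromane] | CC(C)CCCCC(c1c(OCc3ccccc3)c2CCC(C)(C)Oc2cc1OCc4ccccc4)c1c(OCc3ccccc3)c2CCC(C)(C)Oc2cc1OCc4ccccc4
A7 | alternative 3 | 4,4'-[(6-methylheptane-1,1-diyl)bis(2,4-bis(benzyloxy)-6-bromo-3,1-phenylene)]bis(2-methylbutan-2-ol) | CC(C)CCCCC(c1c(OCc3ccccc3)c(CCC(C)(C)O)c(Br)cc1OCc4ccccc4)c1c(OCc3ccccc3)c(CCC(C)(C)O)c(Br)cc1OCc4ccccc4
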